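## Retrosynthetic overview

1. Target ⇐ fluoride cleavage of three Si–O bonds in the 5'R triphenylsilyl ether, whose hydroquinone is masked as two triisopropylsilyl ethers.
2. Key bond C5'–O (the only stereocentre) ⇐ enantioconvergent palladium-catalysed exchange of a C5' phenylsulfonyl group for a silanolate on the complete C27 skeleton (new reaction).
3. C4'–C5' ⇐ alkylation of the sulfone-stabilised C5' anion of the C15 right half with the aryl-bearing C5 allylic bromide.
4. Right half ⇐ (2E,6E)-farnesol (sulfone, terminal oxidative cleavage, Still–Gennari Z-olefination, reduction). Left half ⇐ 2-allyl-6-methylphenol (para C–O bond with (KSO3)2NO, silylation, cross-metathesis with methacrolein, reduction, bromination).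
5. No ring is formed in the route; the benzene ring is bought.

Numbering: chain carbons run from C1' (ArCH2) to C16' (CH2OH). The target is 2E, 5R, 6E, 10E, 14Z.

Assumption: (2E,6E)-farnesol of at least 95 % isomeric purity is used as bought. Compounds 4, 5 and 18 are racemates at one carbon; this centre is destroyed (4, 5) or made convergent (18).

Assumption: the (R,R) enantiomer of the ligand in step 12 is taken as the one that gives the 5'R product; if the first run shows the opposite sense, its mirror image is used.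

## Route

Step 1
Reactants: 1 (2E,6E)-farnesol
Product: 3 (2E,6E)-farnesyl phenyl sulfone, via farnesyl bromide 2 (not isolated)
Conditions: PBr3, Et2O, 0 °C; then PhSO2Na, DMF, rt
Reagents that add atoms: phosphorus tribromide BrP(Br)Br; sodium benzenesulfinate [Na+].[O-]S(=O)c1ccccc1
Why: Bromination of the primary allylic alcohol and SN2 S-alkylation of sulfinate keep both E alkenes and install the sulfone that later acidifies, epimerises and leaves from C5'.

Step 2
Reactants: 3 (2E,6E)-farnesyl phenyl sulfone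
Product: 5 racemic 10,11-epoxyfarnesyl phenyl sulfone, via bromohydrin 4 (not isolated)
Conditions: NBS, THF/H2O (3:1), 0 °C; then K2CO3, MeOH, rt
Reagents that add atoms: N-bromosuccinimide O=C1CCC(=O)N1Br; water O
Why: Van Tamelen terminal bromohydrin formation is selective for the terminal trisubstituted alkene (the 2,3-alkene is deactivated by the allylic sulfone), and carbonate closes the epoxide by intramolecular SN2; the new centre is racemic and is removed in step 3.

Step 3
Reactants: 5 racemic 10,11-epoxyfarnesyl phenyl sulfone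
Product: 6 (4E,8E)-4,8-dimethyl-10-(phenylsulfonyl)deca-4,8-dienal
Conditions: H5IO6, THF/Et2O, 0 °C
Reagents that add atoms: none
Why: Periodic acid opens the epoxide and cleaves the resulting glycol (Malaprade cleavage) without touching the trisubstituted alkenes; the epoxide oxygen stays on the aldehyde and the isopropylidene carbons leave as acetone.

Step 4
Reactants: 6 (4E,8E)-4,8-dimethyl-10-(phenylsulfonyl)deca-4,8-dienal; 7 ethyl 2-[bis(2,2,2-trifluoroethoxy)phosphoryl]propanoate
Product: 8 ethyl (2Z,6E,10E)-2,6,10-trimethyl-12-(phenylsulfonyl)dodeca-2,6,10-trienoate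
Conditions: KN(SiMe3)2, 18-crown-6, THF, −78 °C
Reagents that add atoms: none
Why: Still–Gennari olefination with the electron-poor phosphonate under dissociating conditions gives the kinetic Z trisubstituted enoate (C14'=C15'), and the pre-formed phosphonate anion does not deprotonate the sulfone.

Step 5
Reactants: 8 ethyl (2Z,6E,10E)-2,6,10-trimethyl-12-(phenylsulfonyl)dodeca-2,6,10-trienoate
Product: 9 (2Z,6E,10E)-2,6,10-trimethyl-12-(phenylsulfonyl)dodeca-2,6,10-trien-1-ol
Conditions: i-Bu2AlH (2.5 equiv), CH2Cl2, −78 °C; potassium sodium tartrate work-up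
Reagents that add atoms: none
Why: Hydride 1,2-reduction of the enoate gives the Z allylic alcohol (C16'–OH) without alkene isomerisation or attack on the sulfone.

Step 6
Reactants: 10 2-allyl-6-methylphenol
Product: 11 2-allyl-6-methyl-1,4-benzoquinone
Conditions: (KSO3)2NO (2.2 equiv), KH2PO4, H2O/acetone, 0 °C to rt
Reagents that add atoms: potassium nitrosodisulfonate [K+].[K+].[O]N(S(=O)(=O)[O-])S(=O)(=O)[O-]
Why: Teuber oxidation places oxygen only at the free para position of the 2,6-disubstituted phenol, which fixes the required 2-alkyl-6-methyl hydroquinone pattern.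

Step 7
Reactants: 11 2-allyl-6-methyl-1,4-benzoquinone
Product: 13 2-allyl-6-methyl-1,4-bis(triisopropylsilyloxy)benzene, via hydroquinone 12 (not isolated)
Conditions: Na2S2O4, EtOAc/H2O, rt; then i-Pr3SiOTf, 2,6-lutidine, CH2Cl2, 0 °C to rt
Reagents that add atoms: triisopropylsilyl trifluoromethanesulfonate CC(C)[Si](C(C)C)(C(C)C)OS(=O)(=O)C(F)(F)F
Why: Dithionite reduction of the quinone and O-silylation with the silyl triflate (strong enough for the hindered OH) give base- and organolithium-stable aryl silyl ethers that fluoride removes at the end.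

Step 8
Reactants: 13 2-allyl-6-methyl-1,4-bis(triisopropylsilyloxy)benzene; 14 methacrolein (5 equiv)
Product: 15 (2E)-2-methyl-4-[3-methyl-2,5-bis(triisopropylsilyloxy)phenyl]but-2-enal
Conditions: second-generation Hoveyda–Grubbs catalyst RuCl2(H2IMes)(=CH-C6H4-2-O-i-Pr) (5 mol %), CH2Cl2, 40 °C
Reagents that add atoms: none
Why: Olefin cross-metathesis of a terminal alkene with methacrolein gives the trisubstituted enal with high E selectivity, which sets the C2'=C3' geometry.

Step 9
Reactants: 15 (2E)-2-methyl-4-[3-methyl-2,5-bis(triisopropylsilyloxy)phenyl]but-2-enal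
Product: 16 (2E)-2-methyl-4-[3-methyl-2,5-bis(triisopropylsilyloxy)phenyl]but-2-en-1-ol
Conditions: i-Bu2AlH, CH2Cl2, −78 °C
Reagents that add atoms: none
Why: Clean 1,2-hydride reduction of the enal gives the E allylic alcohol.

Step 10
Reactants: 16 (2E)-2-methyl-4-[3-methyl-2,5-bis(triisopropylsilyloxy)phenyl]but-2-en-1-ol
Product: 17 1-[(2E)-4-bromo-3-methylbut-2-en-1-yl]-3-methyl-2,5-bis(triisopropylsilyloxy)benzene
Conditions: CBr4, PPh3, CH2Cl2, 0 °C; used crude
Reagents that add atoms: carbon tetrabromide BrC(Br)(Br)Br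
Why: Appel bromination converts the primary allylic alcohol by SN2 without allylic transposition or loss of E geometry.

Step 11
Reactants: 9 (2Z,6E,10E)-2,6,10-trimethyl-12-(phenylsulfonyl)dodeca-2,6,10-trien-1-ol; 17 1-[(2E)-4-bromo-3-methylbut-2-en-1-yl]-3-methyl-2,5-bis(triisopropylsilyloxy)benzene
Product: 18 (2Z,6E,10E,14E)-2,6,10,14-tetramethyl-16-[3-methyl-2,5-bis(triisopropylsilyloxy)phenyl]-12-(phenylsulfonyl)hexadeca-2,6,10,14-tetraen-1-ol (racemic at C12, which is C5')
Conditions: n-BuLi (2.1 equiv), THF/DMPU, −78 °C; then 17, −78 to −30 °C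
Reagents that add atoms: none
Why: Biellmann/Julia-type alkylation of the alkoxide/α-sulfonyl allyl dianion occurs at the α-carbon by SN2 on the primary allylic bromide and forms C4'–C5' with all four alkene geometries intact; C5' is racemic here and is corrected in step 12.

Step 12
Reactants: 18 (2Z,6E,10E,14E)-2,6,10,14-tetramethyl-16-[3-methyl-2,5-bis(triisopropylsilyloxy)phenyl]-12-(phenylsulfonyl)hexadeca-2,6,10,14-tetraen-1-ol
Product: 19 (2Z,6E,10E,12R,14E)-2,6,10,14-tetramethyl-16-[3-methyl-2,5-bis(triisopropylsilyloxy)phenyl]-12-(triphenylsilyloxy)hexadeca-2,6,10,14-tetraen-1-ol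
Conditions: Pd2(dba)3·CHCl3 (2.5 mol %), (R,R)-DACH-phenyl Trost ligand (7.5 mol %), Ph3SiOH (2 equiv), Cs2CO3 (1.2 equiv), THF, 50 °C
Reagents that add atoms: triphenylsilanol O[Si](c1ccccc1)(c1ccccc1)c1ccccc1
Why: Proposed new method: zerovalent palladium ionises the allylic C–S bond with inversion to a 1,3,3-trisubstituted allyl complex whose C6'=C7' geometry is held (no sigma-bonding at the fully substituted terminus), the two enantiomeric manifolds interconvert through sulfinate return and base-mediated epimerisation of the acidic C5'–H of 18 (Curtin–Hammett), and the bulky caesium triphenylsilanolate attacks the less hindered C5' terminus anti to palladium in the matched complex to form a C–O bond that cannot re-ionise, so the 5'R centre is set in the C–O bond-forming step; the closest known reactions are palladium-catalysed substitution of allylic sulfones by carbon nucleophiles, the use of triphenylsilanol as a water surrogate in allylpalladium chemistry, and palladium/Trost-ligand deracemisation of allylic carbonates with oxygen nucleophiles.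

Step 13
Reactants: 19 (2Z,6E,10E,12R,14E)-2,6,10,14-tetramethyl-16-[3-methyl-2,5-bis(triisopropylsilyloxy)phenyl]-12-(triphenylsilyloxy)hexadeca-2,6,10,14-tetraen-1-ol
Product: 20 2-[(2E,5R,6E,10E,14Z)-5,16-dihydroxy-3,7,11,15-tetramethylhexadeca-2,6,10,14-tetraen-1-yl]-6-methylbenzene-1,4-diol (CNP0151872.2)
Conditions: Bu4NF (3.5 equiv), AcOH (3.5 equiv), THF, 0 °C to rt, argon; aqueous Na2S2O4 wash
Reagents that add atoms: none
Why: Buffered fluoride desilylation cleaves the two aryl silyl ethers and the secondary triphenylsilyl ether in one operation without acid (no chroman formation, no allylic ionisation) and without touching C5'.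

## Compound list

1 | (2E,6E)-farnesol | CC(C)=CCC/C(C)=C/CC/C(C)=C/CO | starting material
2 | (2E,6E)-farnesyl bromide | CC(C)=CCC/C(C)=C/CC/C(C)=C/CBr | intermediate
3 | (2E,6E)-farnesyl phenyl sulfone | CC(C)=CCC/C(C)=C/CC/C(C)=C/CS(=O)(=O)c1ccccc1 | intermediate
4 | (6E,10E)-3-bromo-2,6,10-trimethyl-12-(phenylsulfonyl)dodeca-6,10-dien-2-ol, racemic | CC(C)(O)C(Br)CC/C(C)=C/CC/C(C)=C/CS(=O)(=O)c1ccccc1 | intermediate
5 | 2,2-dimethyl-3-[(3E,7E)-3,7-dimethyl-9-(phenylsulfonyl)nona-3,7-dien-1-yl]oxirane, racemic | CC1(C)OC1CC/C(C)=C/CC/C(C)=C/CS(=O)(=O)c1ccccc1 | intermediate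
6 | (4E,8E)-4,8-dimethyl-10-(phenylsulfonyl)deca-4,8-dienal | O=CCC/C(C)=C/CC/C(C)=C/CS(=O)(=O)c1ccccc1 | intermediate
7 | ethyl 2-[bis(2,2,2-trifluoroethoxy)phosphoryl]propanoate | CCOC(=O)C(C)P(=O)(OCC(F)(F)F)OCC(F)(F)F | starting material
8 | ethyl (2Z,6E,10E)-2,6,10-trimethyl-12-(phenylsulfonyl)dodeca-2,6,10-trienoate | CCOC(=O)/C(C)=C\CC/C(C)=C/CC/C(C)=C/CS(=O)(=O)c1ccccc1 | intermediate
9 | (2Z,6E,10E)-2,6,10-trimethyl-12-(phenylsulfonyl)dodeca-2,6,10-trien-1-ol | OC/C(C)=C\CC/C(C)=C/CC/C(C)=C/CS(=O)(=O)c1ccccc1 | intermediate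
10 | 2-allyl-6-methylphenol | C=CCc1cccc(C)c1O | starting material
11 | 2-allyl-6-methyl-1,4-benzoquinone | C=CCC1=CC(=O)C=C(C)C1=O | intermediate
12 | 2-allyl-6-methylbenzene-1,4-diol | C=CCc1cc(O)cc(C)c1O | intermediate
13 | 2-allyl-6-methyl-1,4-bis(triisopropylsilyloxy)benzene | C=CCc1cc(O[Si](C(C)C)(C(C)C)C(C)C)cc(C)c1O[Si](C(C)C)(C(C)C)C(C)C | intermediate
14 | methacrolein | CC(=C)C=O | starting material
15 | (2E)-2-methyl-4-[3-methyl-2,5-bis(triisopropylsilyloxy)phenyl]but-2-enal | O=C/C(C)=C/Cc1cc(O[Si](C(C)C)(C(C)C)C(C)C)cc(C)c1O[Si](C(C)C)(C(C)C)C(C)C | intermediate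
16 | (2E)-2-methyl-4-[3-methyl-2,5-bis(triisopropylsilyloxy)phenyl]but-2-en-1-ol | OC/C(C)=C/Cc1cc(O[Si](C(C)C)(C(C)C)C(C)C)cc(C)c1O[Si](C(C)C)(C(C)C)C(C)C | intermediate
17 | 1-[(2E)-4-bromo-3-methylbut-2-en-1-yl]-3-methyl-2,5-bis(triisopropylsilyloxy)benzene | BrC/C(C)=C/Cc1cc(O[Si](C(C)C)(C(C)C)C(C)C)cc(C)c1O[Si](C(C)C)(C(C)C)C(C)C | intermediate
18 | (2Z,6E,10E,14E)-2,6,10,14-tetramethyl-16-[3-methyl-2,5-bis(triisopropylsilyloxy)phenyl]-12-(phenylsulfonyl)hexadeca-2,6,10,14-tetraen-1-ol, racemic at C12 | C/C(=C/CC/C(C)=C/CC/C(C)=C/C(C/C(C)=C/Cc1cc(O[Si](C(C)C)(C(C)C)C(C)C)cc(C)c1O[Si](C(C)C)(C(C)C)C(C)C)S(=O)(=O)c1ccccc1)CO | intermediate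
19 | (2Z,6E,10E,12R,14E)-2,6,10,14-tetramethyl-16-[3-methyl-2,5-bis(triisopropylsilyloxy)phenyl]-12-(triphenylsilyloxy)hexadeca-2,6,10,14-tetraen-1-ol | C/C(=C/CC/C(C)=C/CC/C(C)=C/[C@H](O[Si](c1ccccc1)(c1ccccc1)c1ccccc1)C/C(C)=C/Cc1cc(O[Si](C(C)C)(C(C)C)C(C)C)cc(C)c1O[Si](C(C)C)(C(C)C)C(C)C)CO | intermediate
20 | 2-[(2E,5R,6E,10E,14Z)-5,16-dihydroxy-3,7,11,15-tetramethylhexadeca-2,6,10,14-tetraen-1-yl]-6-methylbenzene-1,4-diol | C/C(=C/CC/C(C)=C/CC/C(C)=C/[C@H](O)C/C(C)=C/Cc1cc(O)cc(C)c1O)CO | target

## Step count and risks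

Total step count: 13 (steps 1–5 right half, steps 6–10 left half, steps 11–13 union and end game).
Longest linear sequence: 8 steps (1–5 then 11–13; the branch 6–10 then 11–13 is equally long).

The three steps most likely to fail:

Step 12 (the new reaction). Possible failures are slow ionisation of the trialkyl-substituted allylic sulfone, loss of a β-hydrogen from the allyl complex to give a triene, attack at C7' to give the tertiary ether, base-induced drift of 18 to the vinyl sulfone, and low selectivity between the two allyl manifolds. The fallback uses known chemistry, sets out from 18 and comes back to the route at 20. Compound 18 is deprotonated twice with LiN(i-Pr)2 (2.2 equiv, THF, −78 °C) and the α-sulfonyl carbanion is oxidised with Me3SiOOSiMe3 (oxidative desulfonylation) to (2E,6E,10E,14Z)-16-hydroxy-3,7,11,15-tetramethyl-1-[3-methyl-2,5-bis(triisopropylsilyloxy)phenyl]hexadeca-2,6,10,14-tetraen-5-one F1. Corey–Bakshi–Shibata reduction of this enone with (S)-2-methyl-CBS-oxazaborolidine and catecholborane (toluene, −78 °C; the β,β-disubstituted alkenyl group acts as the large group) gives (2Z,6E,10E,12R,14E)-2,6,10,14-tetramethyl-16-[3-methyl-2,5-bis(triisopropylsilyloxy)phenyl]hexadeca-2,6,10,14-tetraene-1,12-diol F2. Bu4NF/AcOH in THF then removes the two aryl silyl groups and gives 20.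

Step 11 (dianion alkylation). The lithium alkoxide/α-sulfonyl dianion may be poorly soluble or may give low conversion with the sensitive allylic bromide. The fallback replaces the dianion by a protect–couple–unmask sequence; it sets out from 9 and comes back at 18. The hydroxyl of 9 is silylated (TBSCl, imidazole, DMF) to tert-butyldimethyl{[(2Z,6E,10E)-2,6,10-trimethyl-12-(phenylsulfonyl)dodeca-2,6,10-trien-1-yl]oxy}silane F3. Its mono-anion (n-BuLi 1.05 equiv, THF/DMPU, −78 °C) is alkylated with 17 to give the tert-butyldimethylsilyl ether of 18 F4. PPTS in MeOH at rt then removes only the primary alkyl silyl ether (the aryl triisopropylsilyl ethers stay) and returns 18.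

Step 13 (final desilylation). The free ortho-prenyl hydroquinone is air-sensitive and under basic fluoride can oxidise and cyclise to a chromenol. The fallback changes the end game to a redox detour; it sets out from 19 and comes back at 20. After Bu4NF/AcOH the crude product is oxidised at once with Ag2O (Et2O, rt) and isolated and purified as the air-stable 2-[(2E,5R,6E,10E,14Z)-5,16-dihydroxy-3,7,11,15-tetramethylhexadeca-2,6,10,14-tetraen-1-yl]-6-methyl-1,4-benzoquinone F5. Reduction with Na2S2O4 (EtOAc/H2O, rt, argon) then gives 20 as a clean last operation.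

Further compounds
F1 | step 12 | (2E,6E,10E,14Z)-16-hydroxy-3,7,11,15-tetramethyl-1-[3-methyl-2,5-bis(triisopropylsilyloxy)phenyl]hexadeca-2,6,10,14-tetraen-5-one | C/C(=C/CC/C(C)=C/CC/C(C)=C/C(=O)C/C(C)=C/Cc1cc(O[Si](C(C)C)(C(C)C)C(C)C)cc(C)c1O[Si](C(C)C)(C(C)C)C(C)C)CO
F2 | step 12 | (2Z,6E,10E,12R,14E)-2,6,10,14-tetramethyl-16-[3-methyl-2,5-bis(triisopropylsilyloxy)phenyl]hexadeca-2,6,10,14-tetraene-1,12-diol | C/C(=C/CC/C(C)=C/CC/C(C)=C/[C@H](O)C/C(C)=C/Cc1cc(O[Si](C(C)C)(C(C)C)C(C)C)cc(C)c1O[Si](C(C)C)(C(C)C)C(C)C)CO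
F3 | step 11 | tert-butyldimethyl{[(2Z,6E,10E)-2,6,10-trimethyl-12-(phenylsulfonyl)dodeca-2,6,10-trien-1-yl]oxy}silane | CC(C)(C)[Si](C)(C)OC/C(C)=C\CC/C(C)=C/CC/C(C)=C/CS(=O)(=O)c1ccccc1
F4 | step 11 | tert-butyldimethylsilyl ether of 18 (racemic at the sulfone carbon) | C/C(=C/CC/C(C)=C/CC/C(C)=C/C(C/C(C)=C/Cc1cc(O[Si](C(C)C)(C(C)C)C(C)C)cc(C)c1O[Si](C(C)C)(C(C)C)C(C)C)S(=O)(=O)c1ccccc1)CO[Si](C)(C)C(C)(C)C
F5 | step 13 | 2-[(2E,5R,6E,10E,14Z)-5,16-dihydroxy-3,7,11,15-tetramethylhexadeca-2,6,10,14-tetraen-1-yl]-6-methyl-1,4-benzoquinone | C/C(=C/CC/C(C)=C/CC/C(C)=C/[C@H](O)C/C(C)=C/CC1=CC(=O)C=C(C)C1=O)CO
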